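The pyranone ring C is disconnected at its aryl ether bond O1–C8a. An intramolecular copper-mediated O-arylation joins the enol oxygen on C2 (the carbon carrying ring B) to the brominated ring-A carbon ortho to the C4 acyl group. One operation therefore closes ring C and delivers the whole apigenin skeleton with its three oxygens differentiated. The precursor is an open-chain 1-(2-bromoaryl)-3-aryl-1,3-diketone: ring A carries bromine and two allyl ethers (future 5-OH and 7-OH), ring B a benzyl ether (future 4'-OH). After deallylation only 7-OH should react, because 5-OH is tied to the C4 carbonyl by a hydrogen bond.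

Key step: step 5

Assumption: the target has no stereogenic element, so no stereocontrol is needed; the sulfate is carried as its potassium salt and the free hydrogen sulfate drawn for the target is released only in the last operation.

Step 1
Reactants: 1 5-bromoresorcinol; 2 allyl bromide
Product: 3 1,3-bis(allyloxy)-5-bromobenzene
Conditions: allyl bromide (2.5 equiv), K2CO3, DMF, 60 °C
Reagents that add atoms: allyl bromide (2), C=CCBr
Why: Williamson etherification, in which carbonate in a polar aprotic solvent should O-alkylate both phenoxides of the symmetric resorcinol with the reactive allylic bromide.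

Step 2
Reactants: 3 1,3-bis(allyloxy)-5-bromobenzene
Product: 5 2,4-bis(allyloxy)-6-bromobenzaldehyde, via aryl iminium chloride 4 (not isolated)
Conditions: POCl3, DMF, 0 → 80 °C; then ice, aq. NaOAc
Reagents that add atoms: N,N-dimethylformamide, CN(C)C=O; water, O
Why: Vilsmeier–Haack formylation, in which the chloroiminium electrophile should attack the carbon para to one allyloxy group and ortho to the other (next to bromine) and not the more crowded carbon flanked by both ethers, after which aqueous acetate hydrolyses the iminium salt to the aldehyde.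

Step 3
Reactants: 5 2,4-bis(allyloxy)-6-bromobenzaldehyde; 6 4'-(benzyloxy)acetophenone
Product: 8 rac-3-[2,4-bis(allyloxy)-6-bromophenyl]-1-[4-(benzyloxy)phenyl]-3-hydroxypropan-1-one, via lithium enolate 7 (not isolated)
Conditions: 6, LDA (1.0 equiv), THF, −78 °C; then 5, −78 °C; AcOH quench at −78 °C
Reagents that add atoms: none
Why: Directed aldol addition, in which the preformed lithium enolate adds to the non-enolisable aldehyde at low temperature without touching the aryl bromide and a cold acidic quench suppresses retro-aldol and dehydration; the carbinol centre forms racemic and is erased in step 4.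

Step 4
Reactants: 8 rac-3-[2,4-bis(allyloxy)-6-bromophenyl]-1-[4-(benzyloxy)phenyl]-3-hydroxypropan-1-one
Product: 9 1-[2,4-bis(allyloxy)-6-bromophenyl]-3-[4-(benzyloxy)phenyl]propane-1,3-dione
Conditions: IBX (2 equiv), EtOAc, 77 °C
Reagents that add atoms: none
Why: IBX oxidation of a β-hydroxy ketone to the 1,3-diketone, which should be fast at this electron-rich benzylic carbinol and should leave the activated methylene, the allyl ethers and the benzyl ether alone.

Step 5
Reactants: 9 1-[2,4-bis(allyloxy)-6-bromophenyl]-3-[4-(benzyloxy)phenyl]propane-1,3-dione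
Product: 10 5,7-bis(allyloxy)-2-[4-(benzyloxy)phenyl]-4H-chromen-4-one
Conditions: CuI (10 mol%), 1,10-phenanthroline (20 mol%), K2CO3 (2 equiv), DMF, 100 °C, Ar
Reagents that add atoms: none
Why: Carbonate deprotonates the acidic C3 methylene, and the enolate binds copper(I) as an O,O-chelate that holds the metal beside the ortho C–Br bond, so that oxidative addition and C–O reductive elimination (or the equivalent acyl-activated ipso substitution) forge O1–C8a. The closest known reaction type is the copper-catalysed intramolecular Ullmann O-arylation of 1-(2-haloaryl)-1,3-diketones to flavones and chromones. Ring C closes in a 6-exo mode, the enol oxygen attacking an aromatic sp2 carbon whose bromide departs outside the new ring. No stereocentre is created. The step needs O- over C-arylation and the correct oxygen, and the substrate secures both: C-arylation at C3 or attack by the oxygen on the ring-A-bound carbonyl would each require a four-membered ring, so only the enol oxygen on the ring-B-bound carbon can reach C8a. The bromide lies meta to both allyloxy donors and ortho to the acyl group, so it is not deactivated, and the allyl and benzyl ethers should be inert to copper(I) and carbonate at this temperature, which is well below that of an aryl allyl ether Claisen rearrangement.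

Step 6
Reactants: 10 5,7-bis(allyloxy)-2-[4-(benzyloxy)phenyl]-4H-chromen-4-one
Product: 11 2-[4-(benzyloxy)phenyl]-5,7-dihydroxy-4H-chromen-4-one (4'-O-benzylapigenin)
Conditions: Pd(PPh3)4 (5 mol%), morpholine (6 equiv), THF, rt; dilute aq. HCl work-up
Reagents that add atoms: none
Why: Tsuji–Trost deallylation, in which Pd(0) ionises each aryl allyl ether to a π-allyl complex and a stabilised phenoxide and morpholine traps the allyl fragment irreversibly, while the benzyl ether and the flavone core should not react.

Step 7
Reactants: 11 2-[4-(benzyloxy)phenyl]-5,7-dihydroxy-4H-chromen-4-one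
Product: 13 potassium 2-[4-(benzyloxy)phenyl]-5-hydroxy-4-oxo-4H-chromen-7-yl sulfate, via pyridinium sulfate monoester 12 (not isolated)
Conditions: SO3·pyridine (2 equiv), pyridine, 25–40 °C; then KOH, MeOH/H2O, 0 °C, to pH 8; C18 desalting
Reagents that add atoms: sulfur trioxide–pyridine complex, O=S(=O)([O-])[n+]1ccccc1; potassium hydroxide, [K+].[OH-]
Why: O-sulfation of a phenol with an amine–sulfur trioxide complex, in which 7-OH should be the only reactive hydroxyl because 5-OH is locked in a hydrogen bond to the C4 carbonyl and the 4'-oxygen is benzylated, and neutralisation with KOH gives the base-stable potassium salt free of amine.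

Step 8
Reactants: 13 potassium 2-[4-(benzyloxy)phenyl]-5-hydroxy-4-oxo-4H-chromen-7-yl sulfate
Product: 15 apigenin 7-sulfate (5-hydroxy-2-(4-hydroxyphenyl)-4-oxo-4H-chromen-7-yl hydrogen sulfate), via potassium apigenin 7-sulfate 14 (not isolated)
Conditions: H2 (1 atm), 10% Pd/C, MeOH/H2O, rt; filter; then 1.0 M HCl (1.0 equiv), 0 °C; C18 (H2O, then MeOH/H2O), lyophilise
Reagents that add atoms: none
Why: Catalytic hydrogenolysis of a benzyl aryl ether over Pd/C, which under one atmosphere at room temperature should spare the aryl sulfate salt and the pyranone C2=C3 bond, followed by cold protonation of the sulfate with one equivalent of strong acid and immediate freeze-drying to limit solvolysis of the monoester.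

Compound list
1 | 5-bromoresorcinol (5-bromobenzene-1,3-diol) | Oc1cc(O)cc(Br)c1 | starting material
2 | allyl bromide (3-bromoprop-1-ene) | C=CCBr | starting material
3 | 1,3-bis(allyloxy)-5-bromobenzene | C=CCOc1cc(Br)cc(OCC=C)c1 | intermediate
4 | N-{[2,4-bis(allyloxy)-6-bromophenyl]methylidene}-N-methylmethanaminium chloride (aryl iminium chloride) | C[N+](C)=Cc1c(Br)cc(OCC=C)cc1OCC=C.[Cl-] | intermediate
5 | 2,4-bis(allyloxy)-6-bromobenzaldehyde | O=Cc1c(Br)cc(OCC=C)cc1OCC=C | intermediate
6 | 4'-(benzyloxy)acetophenone | CC(=O)c1ccc(OCc2ccccc2)cc1 | starting material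
7 | lithium 1-[4-(benzyloxy)phenyl]ethen-1-olate (lithium enolate of 6) | [Li+].[O-]C(=C)c1ccc(OCc2ccccc2)cc1 | intermediate
8 | rac-3-[2,4-bis(allyloxy)-6-bromophenyl]-1-[4-(benzyloxy)phenyl]-3-hydroxypropan-1-one (racemic carbinol) | OC(CC(=O)c1ccc(OCc2ccccc2)cc1)c1c(Br)cc(OCC=C)cc1OCC=C | intermediate
9 | 1-[2,4-bis(allyloxy)-6-bromophenyl]-3-[4-(benzyloxy)phenyl]propane-1,3-dione | O=C(CC(=O)c1ccc(OCc2ccccc2)cc1)c1c(Br)cc(OCC=C)cc1OCC=C | intermediate
10 | 5,7-bis(allyloxy)-2-[4-(benzyloxy)phenyl]-4H-chromen-4-one | O=c1cc(-c2ccc(OCc3ccccc3)cc2)oc2cc(OCC=C)cc(OCC=C)c12 | intermediate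
11 | 2-[4-(benzyloxy)phenyl]-5,7-dihydroxy-4H-chromen-4-one (4'-O-benzylapigenin) | O=c1cc(-c2ccc(OCc3ccccc3)cc2)oc2cc(O)cc(O)c12 | intermediate
12 | pyridinium 2-[4-(benzyloxy)phenyl]-5-hydroxy-4-oxo-4H-chromen-7-yl sulfate | O=c1cc(-c2ccc(OCc3ccccc3)cc2)oc2cc(OS(=O)(=O)[O-])cc(O)c12.c1cc[nH+]cc1 | intermediate
13 | potassium 2-[4-(benzyloxy)phenyl]-5-hydroxy-4-oxo-4H-chromen-7-yl sulfate | O=c1cc(-c2ccc(OCc3ccccc3)cc2)oc2cc(OS(=O)(=O)[O-])cc(O)c12.[K+] | intermediate
14 | potassium 5-hydroxy-2-(4-hydroxyphenyl)-4-oxo-4H-chromen-7-yl sulfate (potassium apigenin 7-sulfate) | O=c1cc(-c2ccc(O)cc2)oc2cc(OS(=O)(=O)[O-])cc(O)c12.[K+] | intermediate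
15 | apigenin 7-sulfate (5-hydroxy-2-(4-hydroxyphenyl)-4-oxo-4H-chromen-7-yl hydrogen sulfate) | O=c1cc(-c2ccc(O)cc2)oc2cc(OS(=O)(=O)O)cc(O)c12 | target

Total step count: 8. Longest linear sequence: 8 steps (1 → 15); ketone 6 enters without prior steps.

Steps most likely to fail

Step 5. Oxidative addition into the aryl bromide may be slow, because the neighbouring acyl group is twisted out of plane by its second ortho substituent. Carbonate-induced retro-Claisen fragmentation of the diketone or reductive loss of bromine could then outrun ring closure. The fallback abandons the aryl halide and closes ring C at O1–C2 by cyclodehydration of a phenol (Baker–Venkataraman logic). It sets out from allyl bromide 2, which with commercial 2',4',6'-trihydroxyacetophenone (K2CO3, acetone, reflux; the hydrogen-bonded hydroxyl stays free) should give 1-[2,4-bis(allyloxy)-6-hydroxyphenyl]ethanone F1. Its dianion (LiHMDS, THF, −78 °C) would be C-acylated by 4-(benzyloxy)benzoyl chloride to 1-[2,4-bis(allyloxy)-6-hydroxyphenyl]-3-[4-(benzyloxy)phenyl]propane-1,3-dione F2. Catalytic p-TsOH in warm toluene should then dehydrate F2 to flavone 10, where the route is rejoined.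

Step 3. Addition to the hindered, electron-rich aldehyde may be reversible on warming (retro-aldol), and the benzylic hydroxyl may eliminate to the chalcone during quench or isolation. The fallback raises the aldehyde to the acid oxidation level and acylates the enolate directly, so that no carbinol is formed. It sets out from aldehyde 5: Pinnick oxidation (NaClO2, NaH2PO4, 2-methyl-2-butene, t-BuOH/H2O) should give 2,4-bis(allyloxy)-6-bromobenzoic acid F3. Oxalyl chloride with catalytic DMF in CH2Cl2 would convert it into 2,4-bis(allyloxy)-6-bromobenzoyl chloride F4. Addition of F4 to two equivalents of lithium enolate 7 (from 6, THF, −78 °C) should give diketone 9 directly, where the route is rejoined without step 4.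

Step 8. The pyranone C2=C3 bond may be over-reduced, or the hydrogenolysis may stall through catalyst inhibition by the ionic substrate. The fallback carries the sulfate as a neutral masked diester and removes the benzyl group without hydrogen. It sets out from 11: 2,2,2-trichloroethyl chlorosulfate with Et3N and DMAP in THF at 0 °C should give 2-[4-(benzyloxy)phenyl]-5-hydroxy-4-oxo-4H-chromen-7-yl 2,2,2-trichloroethyl sulfate F5. BCl3 with pentamethylbenzene in CH2Cl2 at −78 °C would cleave the benzyl ether to 5-hydroxy-2-(4-hydroxyphenyl)-4-oxo-4H-chromen-7-yl 2,2,2-trichloroethyl sulfate F6. Zinc dust and ammonium formate in MeOH should unmask the sulfate as ammonium apigenin 7-sulfate F7. Cold treatment with one equivalent of HCl and C18 desalting then arrives at target 15.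

Further compounds
F1 | step 5 | 1-[2,4-bis(allyloxy)-6-hydroxyphenyl]ethanone | CC(=O)c1c(O)cc(OCC=C)cc1OCC=C
F2 | step 5 | 1-[2,4-bis(allyloxy)-6-hydroxyphenyl]-3-[4-(benzyloxy)phenyl]propane-1,3-dione | O=C(CC(=O)c1ccc(OCc2ccccc2)cc1)c1c(O)cc(OCC=C)cc1OCC=C
F3 | step 3 | 2,4-bis(allyloxy)-6-bromobenzoic acid | O=C(O)c1c(Br)cc(OCC=C)cc1OCC=C
F4 | step 3 | 2,4-bis(allyloxy)-6-bromobenzoyl chloride | O=C(Cl)c1c(Br)cc(OCC=C)cc1OCC=C
F5 | step 8 | 2-[4-(benzyloxy)phenyl]-5-hydroxy-4-oxo-4H-chromen-7-yl 2,2,2-trichloroethyl sulfate | O=c1cc(-c2ccc(OCc3ccccc3)cc2)oc2cc(OS(=O)(=O)OCC(Cl)(Cl)Cl)cc(O)c12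
F6 | step 8 | 5-hydroxy-2-(4-hydroxyphenyl)-4-oxo-4H-chromen-7-yl 2,2,2-trichloroethyl sulfate | O=c1cc(-c2ccc(O)cc2)oc2cc(OS(=O)(=O)OCC(Cl)(Cl)Cl)cc(O)c12
F7 | step 8 | ammonium 5-hydroxy-2-(4-hydroxyphenyl)-4-oxo-4H-chromen-7-yl sulfate | O=c1cc(-c2ccc(O)cc2)oc2cc(OS(=O)(=O)[O-])cc(O)c12.[NH4+]
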